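The alpha run, with more reagent than substrate, had turned 49.6% of its substrate into target after 60.0 min, which is 0.00744 M. The delta and gamma runs, with substrate in excess, read 2.4% and 0.5% at that time.

| flask | substrate | reagent | remark | time |
|---|---|---|---|---|
| alpha | 0.015 M | 0.022 M (in portions, 2) | run made earlier; portions every 30 s |  |
| delta | 0.085 M | 0.022 M (in portions, 2) | run made earlier; portions every 30 s |  |
| gamma | 0.23 M | 0.022 M (in portions, 2) | run made earlier; portions every 30 s |  |
| cedar | 0.020 M | 0.0220 M (in portions, 2) | the portions of reagent follow each other after 30 s, the first at the start | 80 min |
| larch | 0.040 M | 0.0220 M (in portions, 2) | the portions of reagent follow each other after 30 s, the first at the start | 80 min |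
| birch | 0.080 M | 0.0220 M (in portions, 2) | the portions of reagent follow each other after 30 s, the first at the start | 80 min |
| elm | 0.15 M | 0.0220 M (in portions, 2) | the portions of reagent follow each other after 30 s, the first at the start | 80 min |
| maple | 0.30 M | 0.0220 M (in portions, 2) | the portions of reagent follow each other after 30 s, the first at the start | 80 min |

| alpha: time / min | alpha: target / % | delta: time / min | delta: target / % | gamma: time / min | gamma: target / % |
|---|---|---|---|---|---|
| 5.00 | 6.9 | 5.00 | 0 | 5.00 | 0.3 |
| 8.00 | 12.0 | 8.00 | 0.5 | 8.00 | 0.2 |
| 15.0 | 21.3 | 15.0 | 0.7 | 15.0 | 0 |
| 30.0 | 35.1 | 30.0 | 0.4 | 30.0 | 0.4 |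
| 60.0 | 49.6 | 60.0 | 2.4 | 60.0 | 0.5 |

(standard deviation of a reading: 0.3 percentage points)

- [target] at the end for cedar, larch, birch, elm, maple, in this order
- the course of these numbers from the first flask to the last (rises, then falls / hardly changes / rises all the way / falls all the way / falls, then rises)

- the numbers in the tables scatter by 0.3 percentage points (one standard deviation)
- "hardly changes" means that all values lie within two and a half points (for a concentration: within two and a half percent of the largest)

The rule of thumb at the bench is the surplus: each substrate holds one reagent, and what stands over goes on to target. For alpha that gives 0.00700 M, and the reading lies close to it, though already above it. The rule stops at a ratio of reagent to substrate of one. Cedar stands at 1.10, just above that border, and larch at 0.550, below it. Below the border the surplus is negative and promises no target, yet delta, at a ratio of 0.259, read 2.4%, or 0.00204 M.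

Below the border reagent is the limiting reagent, so look at the fraction of it left free. Suppose excess substrate holds the reagent in a fast equilibrium. Free reagent then goes as one over c(substrate) at the start, and target made from it goes the same way. So you carry the excess product, c(target) times the starting c(substrate), which delta puts at 1.73 × 10⁻⁴ M^2. It is a reading from 60.0 min, with the scatter of 0.3 percentage points on it, while the asked time is 80 min, and you carry it over unchanged. For gamma it gives 0.328% against the 0.5% read, a gap inside that scatter.

Your row is then 0.00434 M for larch, 0.00217 M for birch, 0.00116 M for elm and 5.78 × 10⁻⁴ M for maple. Cedar stands above the border, outside what the supposition covers: the product gives 0.00867 M for cedar, more than alpha read, so for cedar you take the neighbour's reading of 0.00744 M as a rough value, though it comes from another charge and from 60.0 min.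

The forecast gives 0.0045 M, 0.0035 M, 0.003 M, 0.002 M and 0.001 M, a course that falls all the way: “So the row falls throughout, though the small values are uncertain.” Its cedar value lies below yours and its birch value above yours.

The flasks give 0.00723 M, 0.00421 M, 0.00214 M, 0.00113 M and 5.64 × 10⁻⁴ M, a course that falls all the way.

    substrate + reagent ⇌ intermediate A (K = 424 /M, k = 160 /M/min)
    intermediate B ⇌ intermediate C (K = 1.70, k = 0.109 /min)
    substrate + reagent ⇌ intermediate B (K = 620 /M, k = 19.6 /M/min)
    reagent + intermediate B → target (k = 20.2 /M/min)

At the end, birch held 0.655% of its reagent charge free and maple 0.173%, a ratio of 3.79 against 3.75 for their substrate charges. The excess product gives 5.78 × 10⁻⁴ M for maple, which holds 5.64 × 10⁻⁴ M, and 0.00116 M for elm, which holds 0.00113 M.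

(Readings and results are calculated with constants of no real substance.)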